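**Plan** (target numbering: ring A = C1–C6, ring B = C6–C11, as in 2,8-dibromo-9-chloro-1,1,5,9-tetramethylspiro[5.5]undecane)

1. Retrosynthesis: the C8–Br/C9–Cl pair goes back, through a halogen interchange and a trans-diaxial chlorohydrin, to a C8=C9 alkene; the C9 methyl goes back to a ring B ketone and the C5 methyl to a C5 ketone.
2. Ring A is then cut at C3–C4 and C1–C6 in one stroke. C4–C5–C6 become the two α-carbons and the carbonyl of a methyl ketone that carries ring B; C1–C2–C3 become a five-carbon bromochloride made from prenol.
3. The enabling feature: in ring A the bromomethine C2 lies between the methylene C3 and the gem-dimethyl carbon C1. C3 can act as a primary SN2 electrophile and C1 as a tertiary cation bridged by the same bromine, a 1,3-dielectrophile matched to the 1,3-dinucleophilic C4/C6 of the C5 ketone.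
4. Forward order: prenol to an enantioenriched bromochloro triflate; one-flask annulation onto a symmetrical ring B ketone (as ketal) builds ring A and the spiro carbon; C5 methyl by methylenation and hydrogenation; ring B desymmetrised to the methylcyclohexene; ring B halogens last.
5. Stereochemistry: C2 from catalytic enantioselective bromochlorination, carried through untouched; C5 from hydrogenation anti to the axial C1 methyl; C6 from a chiral lithium amide; C8/C9 from trans-diaxial epoxide opening followed by a stereospecific diaxial-to-diequatorial halogen interchange.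

Key step: step 3

Assumption: ketal ketone 4 is taken as a catalogue compound, and the ligand enantiomer in step 1 and the base enantiomer in step 6 are those that deliver the configurations drawn.

Step 1
Reactants: 1 3-methylbut-2-en-1-ol (prenol)
Product: 2 (R)-2-bromo-3-chloro-3-methylbutan-1-ol
Conditions: NBS, ClTi(OiPr)3, chiral tridentate Schiff-base ligand (20 mol %), hexane, −20 °C
Reagents that add atoms: N-bromosuccinimide O=C1CCC(=O)N1Br; chlorotitanium triisopropoxide CC(C)O[Ti](Cl)(OC(C)C)OC(C)C
Why: Catalytic enantioselective bromochlorination of an allylic alcohol, in which the titanium-bound alkoxide fixes the face of bromiranium formation and chloride opens it anti at the tertiary carbon (Markovnikov), should set the C–Br stereocentre as R.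

Step 2
Reactants: 2 (R)-2-bromo-3-chloro-3-methylbutan-1-ol
Product: 3 (R)-2-bromo-3-chloro-3-methylbutyl trifluoromethanesulfonate
Conditions: Tf2O, 2,6-di-tert-butyl-4-methylpyridine, CH2Cl2, −78 °C; used cold without purification
Reagents that add atoms: triflic anhydride O=S(=O)(OS(=O)(=O)C(F)(F)F)C(F)(F)F
Why: O-Sulfonylation of the primary alcohol with a non-nucleophilic base at low temperature should leave the C–Br stereocentre untouched and give a leaving group reactive enough for enolate SN2 at −78 °C.

Step 3
Reactants: 4 1-(1,4-dioxaspiro[4.5]decan-8-yl)ethan-1-one; 3 (R)-2-bromo-3-chloro-3-methylbutyl trifluoromethanesulfonate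
Product: 6 (2R)-2-bromo-1,1-dimethylspiro[5.5]undecane-5,9-dione 9-ethylene ketal, via bromochloro ketone 5 (not isolated)
Conditions: LiN(iPr)2 (LDA), THF, −78 °C; 3, −78 to −30 °C; volatiles removed; then (CF3)2CHOH (HFIP), 0 to 23 °C
Reagents that add atoms: none
Why: Proposed new method: the kinetic methyl-side lithium enolate of 4 displaces the primary triflate of 3 (SN2) to give 5, which forms the C3–C4 bond of ring A, and in HFIP the tertiary chloride of 5 ionises with anchimeric help from the vicinal bromine to a bromiranium ion whose tertiary carbon is captured by the methine enol of the ketone, which forms the C1–C6 bond between two fully substituted carbons. The closest known reaction types are the solvolytic, stereospecific bromo-polyene cyclisation of vicinal bromochlorides in HFIP and the acid- or Lewis-acid-mediated α-tert-alkylation of ketone enol derivatives (Conia-type closure); what is new is the ketone enol as terminating nucleophile and the telescoping with the enolate alkylation. Ring A closes as a six-membered ring by Markovnikov (endo-mode) opening of the bromiranium ring at its tertiary carbon by the enol carbon (enolendo), through a chair with bromine equatorial. No new stereocentre is formed: C2 keeps its R configuration because its C–Br bond is never broken (the bromine only bridges to C1 and returns), and the spiro carbon is not yet stereogenic because ring B is still symmetrical. The step needs methyl over methine selectivity in the alkylation (kinetic deprotonation at −78 °C), methine over methylene selectivity in the closure (the methylene enol could only close a four-membered ring) and C- over O-capture (the O-cyclised tertiary enol ether should re-ionise under the HCl set free, so the irreversible C–C closure drains the equilibrium).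

Step 4
Reactants: 6 (2R)-2-bromo-1,1-dimethylspiro[5.5]undecane-5,9-dione 9-ethylene ketal
Product: 7 (2R)-2-bromo-1,1-dimethyl-5-methylidenespiro[5.5]undecan-9-one ethylene ketal
Conditions: Cp2TiMe2, toluene, 70 °C
Reagents that add atoms: dimethyltitanocene C[Ti](C)(C1C=CC=C1)C1C=CC=C1
Why: Petasis methylenation (titanium methylidene formed by loss of methane) should olefinate the hindered, enolisable ketone next to the quaternary spiro carbon under non-basic conditions that spare the secondary bromide and the ketal; no stereocentre is formed.

Step 5
Reactants: 7 (2R)-2-bromo-1,1-dimethyl-5-methylidenespiro[5.5]undecan-9-one ethylene ketal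
Product: 9 (2R,5S)-2-bromo-1,1,5-trimethylspiro[5.5]undecan-9-one, via ketal 8 (not isolated)
Conditions: H2 (1 atm), PtO2, EtOAc, 23 °C; then 2 M HCl, THF, 23 °C
Reagents that add atoms: water O
Why: Heterogeneous catalytic hydrogenation of the exocyclic alkene from the face opposite the axial C1 methyl (ring A chair with bromine equatorial) should place the new C5 methyl axial and cis to bromine (5S), and acid-catalysed ketal hydrolysis then frees the ring B ketone.

Step 6
Reactants: 9 (2R,5S)-2-bromo-1,1,5-trimethylspiro[5.5]undecan-9-one
Product: 10 (2R,5S,6S)-2-bromo-1,1,5-trimethylspiro[5.5]undec-8-en-9-yl trifluoromethanesulfonate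
Conditions: (R,R)-bis(1-phenylethyl)amine, n-BuLi, LiCl, THF, −78 °C; then PhNTf2, −78 to 0 °C
Reagents that add atoms: N-phenylbis(trifluoromethanesulfonimide) O=S(=O)(N(c1ccccc1)S(=O)(=O)C(F)(F)F)C(F)(F)F
Why: Group-selective deprotonation by a chiral lithium amide (the two axial α-hydrogens of ring B are distinguished by the reagent) followed by O-triflation should fix the position of the ring B double bond and so the configuration of the spiro carbon (6S); the (R,R)-base is taken as the enantiomer that converts 4-tert-butylcyclohexanone into its (S)-enol derivative, whose equatorial tert-butyl group corresponds to the equatorial C1 branch here.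

Step 7
Reactants: 10 (2R,5S,6S)-2-bromo-1,1,5-trimethylspiro[5.5]undec-8-en-9-yl trifluoromethanesulfonate
Product: 11 (2R,5S,6S)-2-bromo-1,1,5,9-tetramethylspiro[5.5]undec-8-ene
Conditions: MeZnCl, Pd(PPh3)4 (5 mol %), THF, 50 °C
Reagents that add atoms: methylzinc chloride C[Zn]Cl
Why: Negishi cross-coupling of the alkenyl triflate with a methylzinc reagent under zerovalent palladium catalysis should install the C9 methyl without touching the hindered secondary alkyl bromide or any stereocentre.

Step 8
Reactants: 11 (2R,5S,6S)-2-bromo-1,1,5,9-tetramethylspiro[5.5]undec-8-ene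
Product: 13 (2R,5S,6S,8R,9R)-2-bromo-8-chloro-1,1,5,9-tetramethylspiro[5.5]undecan-9-ol, via epoxide 12 (not isolated)
Conditions: mCPBA, CH2Cl2, 0 °C; then HCl (4 M in 1,4-dioxane), −20 °C
Reagents that add atoms: mCPBA O=C(OO)c1cccc(Cl)c1; hydrogen chloride Cl
Why: Prilezhaev epoxidation should occur on the ring B face opposite the axial C5-bearing branch of the spiro carbon, and hydrogen chloride then opens the epoxide trans-diaxially at the secondary carbon C8, as 5,6-epoxy steroids do, to give the axial 8-chloride (8R) and the axial tertiary 9-alcohol (9R).

Step 9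
Reactants: 13 (2R,5S,6S,8R,9R)-2-bromo-8-chloro-1,1,5,9-tetramethylspiro[5.5]undecan-9-ol
Product: 15 (2R,5S,6S,8S,9S)-2,8-dibromo-9-chloro-1,1,5,9-tetramethylspiro[5.5]undecane, via diaxial bromochloride 14 (not isolated)
Conditions: TMSBr, CH2Cl2, 0 °C; then CHCl3, 60 °C
Reagents that add atoms: bromotrimethylsilane C[Si](C)(C)Br
Why: Tertiary alcohol to bromide exchange through the C9 cation, captured axially anti to the neighbouring chlorine, should give the trans-diaxial 9-bromo-8-chloro compound 14, and the known thermal diaxial-to-diequatorial rearrangement of vicinal trans-dihalides (suprafacial 1,2-interchange, each halogen staying on its own ring face) then moves chlorine to C9 and bromine to C8, which relieves the 1,3-diaxial clash between the C8 halogen and the C5 branch and gives the 8S,9S target.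

**Compound list**

1 | 3-methylbut-2-en-1-ol (prenol) | CC(C)=CCO | starting material
2 | (R)-2-bromo-3-chloro-3-methylbutan-1-ol | OC[C@@H](Br)C(C)(C)Cl | intermediate
3 | (R)-2-bromo-3-chloro-3-methylbutyl trifluoromethanesulfonate | O=S(=O)(OC[C@@H](Br)C(C)(C)Cl)C(F)(F)F | intermediate
4 | 1-(1,4-dioxaspiro[4.5]decan-8-yl)ethan-1-one | CC(=O)C1CCC2(CC1)OCCO2 | starting material
5 | (4R)-4-bromo-5-chloro-1-(1,4-dioxaspiro[4.5]decan-8-yl)-5-methylhexan-1-one | O=C(CC[C@@H](Br)C(C)(C)Cl)C1CCC2(CC1)OCCO2 | intermediate
6 | (2R)-2-bromo-1,1-dimethylspiro[5.5]undecane-5,9-dione 9-ethylene ketal | O=C1CC[C@@H](Br)C(C)(C)C12CCC3(CC2)OCCO3 | intermediate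
7 | (2R)-2-bromo-1,1-dimethyl-5-methylidenespiro[5.5]undecan-9-one ethylene ketal | C=C1CC[C@@H](Br)C(C)(C)C12CCC3(CC2)OCCO3 | intermediate
8 | (2R,5S)-2-bromo-1,1,5-trimethylspiro[5.5]undecan-9-one ethylene ketal | C[C@H]1CC[C@@H](Br)C(C)(C)C12CCC3(CC2)OCCO3 | intermediate
9 | (2R,5S)-2-bromo-1,1,5-trimethylspiro[5.5]undecan-9-one | C[C@H]1CC[C@@H](Br)C(C)(C)C12CCC(=O)CC2 | intermediate
10 | (2R,5S,6S)-2-bromo-1,1,5-trimethylspiro[5.5]undec-8-en-9-yl trifluoromethanesulfonate | C[C@H]1CC[C@@H](Br)C(C)(C)[C@]12CCC(OS(=O)(=O)C(F)(F)F)=CC2 | intermediate
11 | (2R,5S,6S)-2-bromo-1,1,5,9-tetramethylspiro[5.5]undec-8-ene | C[C@H]1CC[C@@H](Br)C(C)(C)[C@]12CCC(C)=CC2 | intermediate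
12 | (2R,5S,6S,8S,9R)-2-bromo-8,9-epoxy-1,1,5,9-tetramethylspiro[5.5]undecane | C[C@H]1CC[C@@H](Br)C(C)(C)[C@]12CC[C@@]3(C)O[C@H]3C2 | intermediate
13 | (2R,5S,6S,8R,9R)-2-bromo-8-chloro-1,1,5,9-tetramethylspiro[5.5]undecan-9-ol | C[C@H]1CC[C@@H](Br)C(C)(C)[C@]12CC[C@@](C)(O)[C@H](Cl)C2 | intermediate
14 | (2R,5S,6S,8R,9R)-2,9-dibromo-8-chloro-1,1,5,9-tetramethylspiro[5.5]undecane | C[C@H]1CC[C@@H](Br)C(C)(C)[C@]12CC[C@@](C)(Br)[C@H](Cl)C2 | intermediate
15 | (2R,5S,6S,8S,9S)-2,8-dibromo-9-chloro-1,1,5,9-tetramethylspiro[5.5]undecane | C[C@H]1CC[C@@H](Br)C(C)(C)[C@]12CC[C@](C)(Cl)[C@@H](Br)C2 | target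

**Totals**

Total step count: 9. Longest linear sequence: 9 steps (1 to 15 through steps 1–9); ketone 4 enters at step 3.

**Steps most likely to fail**

Step 3. The bromiranium ion may hand its bromine to the enol instead of being attacked at carbon, or be captured at oxygen without return. In the alkylation stage the enolate may eliminate triflic acid from 3, and the dioxolane may suffer in the acidic HFIP. Fallback (known chemistry), setting out from 4 and 3 and returning at 6: only the enolate alkylation is run (LDA, THF, −78 °C) and 5 is isolated. 5 is converted with TMSOTf and Et3N (CH2Cl2, 0 °C) into the tetrasubstituted trimethylsilyl enol ether of its methine side F1; the trisubstituted regioisomer is hydrolysed back to 5 and recycled. F1 is then closed by Lewis-acid-mediated α-tert-alkylation of the silyl enol ether with its own tertiary chloride (ZnCl2, CH2Cl2, −40 °C), which rejoins the route at 6.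

Step 6. The chiral base may not discriminate the two ring B α-methylene groups well enough, because the axial α-hydrogens are shielded by the axial C5 branch and ring A may act as a mismatched influence. Fallback, setting out from 9 and returning at 11: MeMgBr with CeCl3 (THF, −78 °C) adds to the ring B ketone to give the tertiary alcohol with axial hydroxyl F2. Dehydration with POCl3 in pyridine (anti elimination toward either neighbouring methylene, no arm preference) gives 11 together with its C6 epimer F3. The two are diastereomers and are separated on AgNO3-impregnated silica.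

Step 9. During the hydroxyl-to-bromide exchange the tertiary C9 centre may lose water or HBr (E1) instead of capturing bromide, which would return alkene rather than 14. Fallback, setting out from 11 and returning at 14: anti addition of a bromine chloride equivalent (NBS, Et4NCl, CH2Cl2, −40 °C). The bromiranium ion should form on the open ring B face, away from the axial C5 branch, and chloride should open it trans-diaxially at C8, the course hypobromous acid takes with 5,6-unsaturated steroids. This gives 14 without a tertiary alcohol, and the same thermal interchange then leads to 15.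

**Further compounds**

F1 | step 3 | [(4R)-4-bromo-5-chloro-1-(1,4-dioxaspiro[4.5]decan-8-ylidene)-5-methylhexyl]oxy(trimethyl)silane | C[Si](C)(C)OC(CC[C@@H](Br)C(C)(C)Cl)=C1CCC2(CC1)OCCO2
F2 | step 6 | (2R,5S)-2-bromo-1,1,5,9-tetramethylspiro[5.5]undecan-9-ol, hydroxyl axial and cis to the C1 branch | C[C@H]1CC[C@@H](Br)C(C)(C)[C@]12CC[C@@](C)(O)CC2
F3 | step 6 | (2R,5S,6R)-2-bromo-1,1,5,9-tetramethylspiro[5.5]undec-8-ene | C[C@H]1CC[C@@H](Br)C(C)(C)[C@@]12CCC(C)=CC2
F0 | step 9 | none | none
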